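## Retrosynthetic overview

- The target comes from its octamethyl ether by global O-demethylation (last step).
- The octamethyl ether comes from a one-flask double enolate/o-quinone methide formal [4+2] annulation on succinic anhydride, which supplies C2–C3–C3'–C2'. Both lactone rings, the C3–C4 and C3'–C4' bonds and all four stereocentres form under one chiral N-heterocyclic carbene.
- The anhydride can deliver only one enolate before its second carboxyl is re-activated, so the phloroglucinol half (ring A) closes first and the pentaoxygenated half (ring B) second, without statistical pairing.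
- The two o-quinone methides are released from bench-stable sulfones: A from 2-hydroxy-4,6-dimethoxybenzaldehyde, an aryl Grignard reagent and sulfinate; B from 2,3,4,5-tetramethoxyphenol, anisaldehyde and sulfinate.
- 2,3,4,5-Tetramethoxyphenol comes from 1,2,3,4-tetramethoxybenzene by lithiation, borylation and oxidation; all benzene rings are bought.

Assumption: the (5aS,10bR) antipode of the aminoindanol triazolium salt is taken to give the (3R,4R) mono-lactone, by analogy with the endo annulations of this catalyst family; this was not verified here, so the first run is checked by chiral HPLC/ECD and the equally available (5aR,10bS) salt is substituted if the sense is opposite.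

## Route

Step 1
Reactants: 1 2-hydroxy-4,6-dimethoxybenzaldehyde; 2 (4-methoxyphenyl)magnesium bromide (2.3 equiv)
Product: 4 3,5-dimethoxy-2-[(4-methoxyphenyl)(4-methylbenzenesulfonyl)methyl]phenol (sulfone A; racemic), via benzhydrol A 3 (not isolated)
Conditions: THF, 0 °C → rt; then p-MeC6H4SO2Na (2 equiv), HCO2H/H2O, 0 °C → rt
Reagents that add atoms: sodium p-toluenesulfinate, Cc1ccc(cc1)S(=O)[O-].[Na+]
Why: Grignard 1,2-addition to the aldehyde (the first equivalent only deprotonates the phenol) gives the benzhydrol, whose doubly donor-stabilised diarylmethyl cation forms in formic acid and is captured at sulfur by sulfinate (SN1 sulfone formation); the benzylic stereocentre is racemic and is erased later when sulfinate is eliminated.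

Step 2
Reactants: 5 1,2,3,4-tetramethoxybenzene
Product: 8 2,3,4,5-tetramethoxyphenol, via aryllithium 6 (not isolated), via lithium arylborate 7 (not isolated)
Conditions: n-BuLi, TMEDA, THF, 0 °C; B(OMe)3, −78 °C → rt; H2O2, AcOH, 0 °C
Reagents that add atoms: hydrogen peroxide, OO
Why: Directed ortho-lithiation next to a methoxy group (the two ring hydrogens are equivalent), borate formation and oxidative boron-to-oxygen aryl migration (boronate oxidation) install the fifth oxygen regiospecifically; no stereocentre is formed.

Step 3
Reactants: 8 2,3,4,5-tetramethoxyphenol; 9 4-methoxybenzaldehyde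
Product: 11 2,3,4,5-tetramethoxy-6-[(4-methoxyphenyl)(4-methylbenzenesulfonyl)methyl]phenol (sulfone B; racemic), via benzhydrol B 10 (not isolated)
Conditions: p-MeC6H4SO2Na (2 equiv), HCO2H/H2O (3:1), rt
Reagents that add atoms: sodium p-toluenesulfinate, Cc1ccc(cc1)S(=O)[O-].[Na+]
Why: Acid-promoted Friedel–Crafts hydroxyalkylation can occur only at the single free ring position (ortho to OH), and the benzhydrol ionises to a diarylmethyl cation that sulfinate traps (three-component sulfonylalkylation, the sulfone counterpart of a Betti/Mannich condensation); the stereocentre is racemic and erased later.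

Step 4
Reactants: 4 sulfone A (1.0 equiv, limiting); 12 succinic anhydride (1.1 equiv); 11 sulfone B (1.05 equiv)
Product: 17 (3S,3'S,4R,4'R)-5,5',6',7,7',8'-hexamethoxy-4,4'-bis(4-methoxyphenyl)-3,3',4,4'-tetrahydro-2H,2'H-[3,3'-bichromene]-2,2'-dione (octamethyl ether of the target), via o-quinone methide A 13 (not isolated), via lactone acid 14 (not isolated), via mixed pivalic anhydride 15 (not isolated), via o-quinone methide B 16 (not isolated)
Conditions: Cs2CO3 (2.2 equiv), THF, 0 °C; 12, (5aS,10bR)-2-mesityl-5a,10b-dihydro-4H,6H-indeno[2,1-b][1,2,4]triazolo[4,3-d][1,4]oxazin-2-ium chloride (C21H22ClN3O, 15 mol%), rt; then PivCl (1.2 equiv), 0 °C; 11, Cs2CO3 (2.2 equiv), rt; AcOH quench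
Reagents that add atoms: none
Why: Proposed new method: base eliminates sulfinate from 4 to give 13, the carbene opens 12 to an acyl azolium carboxylate whose α-deprotonation gives a Z azolium enolate, and this adds endo to the E methide (asynchronous hetero-Diels–Alder, i.e. Michael addition then lactonisation that releases the carbene), so C3/C4 are set cis by the endo approach and in absolute terms by the enolate face left open by the indane; the freed carboxylate 14 is re-activated as 15 and the same catalyst repeats the annulation with 16, so ring B receives the same sense as ring A (catalyst control, the unlike diastereomer being removed by chromatography with Horeau-type gain in ee); the closest known reaction type is the N-heterocyclic carbene-catalysed cis-selective formal [4+2] annulation of azolium enolates from in situ-activated aliphatic carboxylic acids with o-quinone methides released from 2-(tosylmethyl)phenols, together with Lewis base-catalysed enolisation of carboxylic anhydrides.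

Step 5
Reactants: 17 octamethyl ether
Product: 18 (3S,3'S,4R,4'R)-5,5',6',7,7',8'-hexahydroxy-4,4'-bis(4-hydroxyphenyl)-3,3',4,4'-tetrahydro-2H,2'H-[3,3'-bichromene]-2,2'-dione (CNP0064734.1)
Conditions: BBr3 (16 equiv), CH2Cl2, −78 °C → rt; MeOH then H2O, 0 °C, under Ar (aq. Na2S2O4 wash)
Reagents that add atoms: none
Why: BBr3 ether cleavage (Lewis acid activation, then SN2 attack of bromide on methyl) removes all eight aryl methyl groups under non-basic conditions, so the base-labile cis C3/C3' centres are not enolised and any opened lactone recloses on acidic work-up; no stereocentre is touched.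

## Compound list

1 | 2-hydroxy-4,6-dimethoxybenzaldehyde | COc1cc(O)c(C=O)c(OC)c1 | starting material
2 | (4-methoxyphenyl)magnesium bromide | COc1ccc([Mg]Br)cc1 | starting material
3 | benzhydrol A: 2-[hydroxy(4-methoxyphenyl)methyl]-3,5-dimethoxyphenol (racemic) | COc1ccc(cc1)C(O)c1c(O)cc(OC)cc1OC | intermediate
4 | sulfone A: 3,5-dimethoxy-2-[(4-methoxyphenyl)(4-methylbenzenesulfonyl)methyl]phenol (racemic) | COc1ccc(cc1)C(c1c(O)cc(OC)cc1OC)S(=O)(=O)c1ccc(C)cc1 | intermediate
5 | 1,2,3,4-tetramethoxybenzene | COc1ccc(OC)c(OC)c1OC | starting material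
6 | aryllithium: (2,3,4,5-tetramethoxyphenyl)lithium | [Li]c1cc(OC)c(OC)c(OC)c1OC | intermediate
7 | lithium arylborate: lithium trimethoxy(2,3,4,5-tetramethoxyphenyl)borate | [Li+].CO[B-](OC)(OC)c1cc(OC)c(OC)c(OC)c1OC | intermediate
8 | 2,3,4,5-tetramethoxyphenol | COc1cc(O)c(OC)c(OC)c1OC | intermediate
9 | 4-methoxybenzaldehyde | COc1ccc(C=O)cc1 | starting material
10 | benzhydrol B: 2-[hydroxy(4-methoxyphenyl)methyl]-3,4,5,6-tetramethoxyphenol (racemic) | COc1ccc(cc1)C(O)c1c(O)c(OC)c(OC)c(OC)c1OC | intermediate
11 | sulfone B: 2,3,4,5-tetramethoxy-6-[(4-methoxyphenyl)(4-methylbenzenesulfonyl)methyl]phenol (racemic) | COc1ccc(cc1)C(c1c(O)c(OC)c(OC)c(OC)c1OC)S(=O)(=O)c1ccc(C)cc1 | intermediate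
12 | succinic anhydride (oxolane-2,5-dione) | O=C1CCC(=O)O1 | starting material
13 | o-quinone methide A: (6E)-3,5-dimethoxy-6-[(4-methoxyphenyl)methylidene]cyclohexa-2,4-dien-1-one | COc1ccc(cc1)/C=C1/C(=O)C=C(OC)C=C1OC | intermediate
14 | lactone acid: 2-[(3R,4R)-5,7-dimethoxy-4-(4-methoxyphenyl)-2-oxo-3,4-dihydro-2H-chromen-3-yl]acetic acid (3,4-cis; caesium salt in the flask) | O=C1Oc2cc(OC)cc(OC)c2[C@@H](c2ccc(OC)cc2)[C@H]1CC(=O)O | intermediate
15 | mixed pivalic anhydride: 2-[(3R,4R)-5,7-dimethoxy-4-(4-methoxyphenyl)-2-oxo-3,4-dihydro-2H-chromen-3-yl]acetic 2,2-dimethylpropanoic anhydride | O=C1Oc2cc(OC)cc(OC)c2[C@@H](c2ccc(OC)cc2)[C@H]1CC(=O)OC(=O)C(C)(C)C | intermediate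
16 | o-quinone methide B: (6E)-2,3,4,5-tetramethoxy-6-[(4-methoxyphenyl)methylidene]cyclohexa-2,4-dien-1-one | COc1ccc(cc1)/C=C1/C(=O)C(OC)=C(OC)C(OC)=C1OC | intermediate
17 | octamethyl ether: (3S,3'S,4R,4'R)-5,5',6',7,7',8'-hexamethoxy-4,4'-bis(4-methoxyphenyl)-3,3',4,4'-tetrahydro-2H,2'H-[3,3'-bichromene]-2,2'-dione (both lactones 3,4-cis) | O=C1Oc2cc(OC)cc(OC)c2[C@@H](c2ccc(OC)cc2)[C@H]1[C@H]1C(=O)Oc2c(OC)c(OC)c(OC)c(OC)c2[C@H]1c1ccc(OC)cc1 | intermediate
18 | CNP0064734.1: (3S,3'S,4R,4'R)-5,5',6',7,7',8'-hexahydroxy-4,4'-bis(4-hydroxyphenyl)-3,3',4,4'-tetrahydro-2H,2'H-[3,3'-bichromene]-2,2'-dione | O=C1Oc2cc(O)cc(O)c2[C@@H](c2ccc(O)cc2)[C@H]1[C@H]1C(=O)Oc2c(O)c(O)c(O)c(O)c2[C@H]1c1ccc(O)cc1 | target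

## Step count and risks

Total step count: 5. Longest linear sequence: 4 steps (5 → 8 → 11 → 17 → 18).

The three steps most likely to fail:

Step 4 (most likely). The anhydride-derived azolium enolate is unprecedented. Both methides carry a peri methoxy group that slows addition and may erode the cis selectivity. The second annulation uses a hindered, possibly mismatched enolate, and Cs2CO3 can epimerise the cis lactones. The fallback sets out from 4 and comes back to the route at 14. Sulfone 4 is annulated with commercial 4-(benzyloxy)-4-oxobutanoic acid, activated in situ as its mixed pivalic anhydride (PivCl, Cs2CO3, the same triazolium chloride C21H22ClN3O, THF, rt). This is the established activated-aliphatic-acid version of the annulation and gives benzyl 2-[(3R,4R)-5,7-dimethoxy-4-(4-methoxyphenyl)-2-oxo-3,4-dihydro-2H-chromen-3-yl]acetate F1, which is purified and recrystallised to upgrade dr and ee. Hydrogenolysis (H2, 10% Pd/C, EtOAc) then gives 14 as an isolated solid. The second annulation with 11 is run on it as a separate flask operation under the second-stage conditions of step 4 to reach 17.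

Step 3. The stabilised cation may be captured by a second molecule of the electron-rich phenol (triarylmethane) instead of sulfinate, or the hindered position may react slowly with the deactivated aldehyde. The fallback sets out from 8 and comes back at 11. Ortho-formylation (MgCl2, Et3N, paraformaldehyde, MeCN, reflux) gives 2-hydroxy-3,4,5,6-tetramethoxybenzaldehyde F2. Addition of 2 (2.3 equiv, THF, 0 °C) gives benzhydrol 10, here taken on crude. p-MeC6H4SO2Na in HCO2H/H2O converts it into 11, so the carbon–carbon bond formation is separated from the sulfinate capture exactly as in step 1.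

Step 5. Eight ether cleavages are needed on a product whose tetrahydroxylated ring is very air-sensitive, with a risk of partly methylated or C3-epimerised material that cannot be purified as free phenols. The fallback sets out from 17 and comes back at 18. After BBr3 treatment and methanol quench, the crude octaphenol is not isolated. It is evaporated under argon and peracetylated under acid catalysis (Ac2O, Sc(OTf)3 cat., MeCN, 0 °C) to the air-stable octaacetate (3S,3'S,4R,4'R)-4,4'-bis(4-acetoxyphenyl)-2,2'-dioxo-3,3',4,4'-tetrahydro-2H,2'H-[3,3'-bichromene]-5,5',6',7,7',8'-hexayl hexaacetate F3, which is chromatographed and crystallised. The acetates are then removed by acid-catalysed transesterification (HCl in MeOH from AcCl, 0 °C → rt). A brief CF3CO2H/toluene treatment recloses any lactone opened by methanolysis, giving 18.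

Further compounds

F1 | step 4 | benzyl 2-[(3R,4R)-5,7-dimethoxy-4-(4-methoxyphenyl)-2-oxo-3,4-dihydro-2H-chromen-3-yl]acetate | O=C1Oc2cc(OC)cc(OC)c2[C@@H](c2ccc(OC)cc2)[C@H]1CC(=O)OCc1ccccc1
F2 | step 3 | 2-hydroxy-3,4,5,6-tetramethoxybenzaldehyde | O=Cc1c(O)c(OC)c(OC)c(OC)c1OC
F3 | step 5 | (3S,3'S,4R,4'R)-4,4'-bis(4-acetoxyphenyl)-2,2'-dioxo-3,3',4,4'-tetrahydro-2H,2'H-[3,3'-bichromene]-5,5',6',7,7',8'-hexayl hexaacetate | O=C1Oc2cc(OC(C)=O)cc(OC(C)=O)c2[C@@H](c2ccc(OC(C)=O)cc2)[C@H]1[C@H]1C(=O)Oc2c(OC(C)=O)c(OC(C)=O)c(OC(C)=O)c(OC(C)=O)c2[C@H]1c1ccc(OC(C)=O)cc1
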